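**Plan**

- **Retrosynthetic cuts.** The acyl–oxygen bonds at C2 (acetate) and C6 (veratrate) and the C8/C9 epoxide oxygen come off first. Next go the C4–isopropyl bond (ketone plus isopropyl-metal) and the C4 oxygen (via a C4=C5–C6=O enone). What remains is a hydroazulene with a C5=C6 silyl enol ether and a C8=C9 alkene.
- **Enabling feature.** In the seven-membered ring (C1, C5, C6, C7, C8, C9, C10), oxygen-bearing C6 and the epoxide carbons C8/C9 lie on either side of the C7 methylene. At the alkene level the ring is therefore a cyclohepta-1,4-diene. This maps onto a cis-dialkenylcyclopropane built from C6, C7 and C8: cut C1–C10 and redraw C6–C8.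
- **Forward order.** The five-membered ring is bought as 2-methylcyclopentane-1,3-dione. C6/C8/C9/C10 are attached by acylating a cyclopentenyllithium, and C7 by cyclopropanating the derived silyl dienol ether. The seven-membered ring arises in the [3,3] shift that also creates quaternary C1.
- **Stereochemistry.** C2 comes from a catalyst-controlled ketone reduction, and C1 from C2 (bond formation anti to the C2 silyl ether). C5 comes from conjugate borylation/protonation, C6 from hydride attack anti to the C1 methyl, and C4 from α-face isopropyl addition. The epoxide is delivered by the C6 hydroxyl.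

Key step: step 8

Remark on numbering and the reading of the target: C1 = methyl-bearing fusion carbon, C2 = CH–OAc, C3 = CH2, C4 = isopropyl carbinol, C5 = fusion CH, C6 = CH–O-acyl, C7 = CH2, C8 (methyl) and C9 = epoxide carbons, C10 = CH2. The SMILES is read as 1S,2S,4S,5R,6S,8R,9S, which places C1-CH3, C2-OAc, C4-OH, C6-O-acyl and the epoxide oxygen on one face (β) and H5 and isopropyl on the other (α), with a trans ring fusion. TBS = tert-butyldimethylsilyl, TES = triethylsilyl, Bpin = 4,4,5,5-tetramethyl-1,3,2-dioxaborolan-2-yl.

**Step 1**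
Reactants: 1 2-methylcyclopentane-1,3-dione
Product: 2 3-bromo-2-methylcyclopent-2-en-1-one
Conditions: (COBr)2, N,N-dimethylformamide (cat.), CH2Cl2, 0 °C → rt
Reagents that add atoms: oxalyl bromide, O=C(Br)C(=O)Br
Why: Vilsmeier-type activation of the enolised 1,3-dione by the bromoiminium salt followed by addition–elimination of bromide is the standard route from cyclic vinylogous acids to 3-bromoenones, and the symmetry of 1 removes any regiochemical question.

**Step 2**
Reactants: 2 3-bromo-2-methylcyclopent-2-en-1-one
Product: 3 (1S)-3-bromo-2-methylcyclopent-2-en-1-ol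
Conditions: (R)-1-methyl-3,3-diphenyltetrahydro-1H,3H-pyrrolo[1,2-c][1,3,2]oxazaborole (10 mol %), BH3·SMe2, THF, −20 °C; MeOH quench
Reagents that add atoms: none
Why: Corey–Bakshi–Shibata reduction, in which the ketone binds to the oxazaborolidine boron with the fully substituted bromoalkenyl arm as the large and the ring CH2 as the small group, so that the (R)-catalyst sends hydride to the face giving the (S)-carbinol that becomes C2 of the target.

**Step 3**
Reactants: 3 (1S)-3-bromo-2-methylcyclopent-2-en-1-ol
Product: 4 {[(1S)-3-bromo-2-methylcyclopent-2-en-1-yl]oxy}(tert-butyl)dimethylsilane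
Conditions: TBSCl, imidazole, DMF, rt
Reagents that add atoms: tert-butyldimethylsilyl chloride, CC(C)(C)[Si](C)(C)Cl
Why: Imidazole-promoted O-silylation of a secondary allylic alcohol is routine, leaves the stereocentre untouched and installs a group that survives organolithium, zinc carbenoid, heat, hydride and organocerium reagents while marking the β face sterically.

**Step 4**
Reactants: 5 2-methylbut-3-enoic acid (racemic)
Product: 7 N-methoxy-N,2-dimethylbut-3-enamide (racemic), via acyl imidazole 6 (not isolated)
Conditions: 1,1'-carbonyldiimidazole, CH2Cl2, 0 °C; then MeNH(OMe)·HCl, rt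
Reagents that add atoms: N,O-dimethylhydroxylamine hydrochloride, CNOC.Cl; 1,1'-carbonyldiimidazole, O=C(n1ccnc1)n1ccnc1 (imidazolyl group of 6 only)
Why: Weinreb amide formation through the acyl imidazole runs close to neutrality and at or below room temperature, which should keep the β,γ-double bond out of conjugation, and the racemic α-carbon is of no consequence because it becomes sp2 in step 6.

**Step 5**
Reactants: 4 {[(1S)-3-bromo-2-methylcyclopent-2-en-1-yl]oxy}(tert-butyl)dimethylsilane; 7 N-methoxy-N,2-dimethylbut-3-enamide
Product: 9 1-[(3S)-3-(tert-butyldimethylsilyloxy)-2-methylcyclopent-1-en-1-yl]-2-methylbut-3-en-1-one (both C8 epimers), via cyclopentenyllithium 8 (not isolated)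
Conditions: t-BuLi (2 equiv), Et2O, −78 °C; then 7, −78 → −40 °C; sat. aq NH4Cl at −78 °C
Reagents that add atoms: tert-butyllithium, [Li]C(C)(C)C (lithium of 8 only)
Why: Bromine–lithium exchange gives the cyclopentenyllithium, and its Weinreb ketone synthesis stops at the chelated tetrahedral adduct, which a cold mildly acidic quench converts into the β,γ-unsaturated ketone (new C5–C6 bond) as a mixture of C8 epimers.

**Step 6**
Reactants: 9 1-[(3S)-3-(tert-butyldimethylsilyloxy)-2-methylcyclopent-1-en-1-yl]-2-methylbut-3-en-1-one
Product: 10 tert-butyl(dimethyl){[(1S)-2-methyl-3-[(1E)-2-methyl-1-(triethylsilyloxy)buta-1,3-dien-1-yl]cyclopent-2-en-1-yl]oxy}silane (cyclopentenyl cis to vinyl across C6=C8)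
Conditions: TESOTf, Et3N, CH2Cl2, −78 → 0 °C
Reagents that add atoms: triethylsilyl trifluoromethanesulfonate, CC[Si](CC)(CC)OS(=O)(=O)C(F)(F)F
Why: Soft enolisation with silyl triflate and amine removes the only α-hydrogen, C8–H, which is both α to the carbonyl and allylic, to give the silyl dienol ether; the (E)-isomer shown leads directly to the cis-cyclopropane, any (Z)-isomer is carried along, and the conjugated triene is kept at or below 0 °C to avoid 6π electrocyclisation.

**Step 7**
Reactants: 10 silyl dienol ether; 11 diiodomethane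
Product: 12 tert-butyl{[(1S)-3-[(1R,2S)-2-ethenyl-2-methyl-1-(triethylsilyloxy)cyclopropyl]-2-methylcyclopent-2-en-1-yl]oxy}dimethylsilane (cyclopentenyl on C6 and vinyl on C8 cis)
Conditions: Et2Zn, CH2I2, CH2Cl2, −20 → 0 °C; aq NaHCO3 quench
Reagents that add atoms: diiodomethane 11, ICI (CH2 = C7)
Why: Simmons–Smith cyclopropanation (Furukawa variant), in which the electrophilic zinc carbenoid picks the most electron-rich, oxygen-bearing double bond of the triene and adds CH2 stereospecifically syn, so the cis relation of cyclopentenyl and vinyl is kept; the remote C2 centre gives little face bias, so the (1S,2R)-cyclopropane diastereomer is expected as well and is not separated.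

**Step 8**
Reactants: 12 cis-1-cyclopentenyl-2-vinyl-1-silyloxycyclopropane (with its cyclopropane isomers)
Product: 13 (1S,8aS)-1-(tert-butyldimethylsilyloxy)-6,8a-dimethyl-4-(triethylsilyloxy)-1,2,3,5,8,8a-hexahydroazulene (route numbering 1S,2S: C5=C6 TES enol ether, C8=C9 alkene, C1-CH3 cis to C2-OTBS)
Conditions: toluene (degassed, dilute), 2,6-di-tert-butyl-4-methylphenol (cat.), base-washed sealed tube, 150 °C
Reagents that add atoms: none
Why: The reaction is a concerted, thermally allowed [3,3]-sigmatropic shift through an endo-boat array in which C5=C1 and C9=C10 both lie over the three-membered ring, so that C1–C10 forms, the strained and donor-weakened C6–C8 bond breaks, and C5=C6 (as the enol ether) and C8=C9 emerge. The closest known type is the divinylcyclopropane–cycloheptadiene (Cope) rearrangement of 1-silyloxy-1,2-dialkenylcyclopropanes and of 2-vinylcyclopropyl-substituted cycloalkenes that carry a methyl group at the reacting terminus, which give angular-methyl bicycles on heating at roughly 140–190 °C. The seven-membered ring closes by ring expansion, the three cyclopropane carbons and the four alkene carbons becoming one ring annulated to the existing cyclopentene. The only new stereocentre, quaternary C1, is fixed because the boat of the (1R,2S)-cyclopropane presents C10 to the cyclopentene face anti to the C2 silyl ether, which leaves the methyl group cis to that oxygen (1S). The step needs face selectivity at C1 and convergence of the cyclopropane isomers; reversible homolysis of the bis-allylic, oxygen- and methyl-substituted C6–C8 bond should interconvert them at this temperature, and the bulky C2-OTBS group makes the anti transition state the lowest exit (Curtin–Hammett situation). The C1 methyl points toward the C7 hydrogens in the boat, which is why strong heating is required, and the radical inhibitor and base-washed glass protect the enol ether.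

**Step 9**
Reactants: 13 hydroazulene silyl enol ether
Product: 14 (1S,8aS)-1-(tert-butyldimethylsilyloxy)-6,8a-dimethyl-1,5,8,8a-tetrahydroazulen-4(2H)-one (C4=C5–C6=O enone, C8=C9 alkene)
Conditions: Pd(OAc)2 (1.1 equiv), MeCN, rt → 40 °C
Reagents that add atoms: none
Why: Saegusa–Ito oxidation, in which divalent palladium takes over the enolate from silicon at C5 and syn β-hydride elimination can only use a C4 hydrogen because C1 is quaternary, so the C4=C5–C6=O enone forms regiospecifically while the isolated C8=C9 alkene and the TBS ether are spectators.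

**Step 10**
Reactants: 14 dienone
Product: 15 trans-fused β-boryl ketone (1S,2S,4S,5R): C6 ketone, C4-Bpin α, H5 α, C2-OTBS β, C8=C9 alkene
Conditions: B2pin2, CuCl (5 mol %), bis[2-(diphenylphosphino)phenyl] ether (5 mol %), NaOt-Bu (10 mol %), MeOH (2 equiv), THF, rt
Reagents that add atoms: bis(pinacolato)diboron, CC1(C)OB(OC1(C)C)B1OC(C)(C)C(C)(C)O1
Why: Copper-catalysed conjugate borylation places boron on the β-carbon C4 from the α face, away from the C1 methyl and the C2 silyl ether, leaves the unactivated C8=C9 alkene alone, and methanol protonates the enolate at C5, where the alkoxide present can equilibrate the centre to the isomer with H5 α (C6 trans to the boryl group, trans ring fusion).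

**Step 11**
Reactants: 15 β-boryl ketone
Product: 16 6β-alcohol (1S,2S,4S,5R,6S): C6-OH β, C4-Bpin α, H5 α, C2-OTBS β, C8=C9 alkene
Conditions: LiBH(s-Bu)3, THF, −78 °C; aq NH4Cl (non-oxidative work-up)
Reagents that add atoms: none
Why: Sterically controlled ketone reduction, since in the trans-fused ring the axial C1 methyl is 1,3 to C6 and shields the β face, so the bulky borohydride should come in along the equatorial α trajectory and give the axial 6β-alcohol (6S), the outcome known for 6-oxo-5α-steroids and 3-axially substituted cyclohexanones.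

**Step 12**
Reactants: 16 6β-alcohol
Product: 17 6β-TES ether (1S,2S,4S,5R,6S): C6-OTES β, C4-Bpin α, C2-OTBS β, C8=C9 alkene
Conditions: TESOTf, 2,6-lutidine, CH2Cl2, −78 → 0 °C
Reagents that add atoms: triethylsilyl trifluoromethanesulfonate, CC[Si](CC)(CC)OS(=O)(=O)C(F)(F)F
Why: Silyl triflate with a hindered pyridine base silylates even axial secondary alcohols at low temperature, and a TES ether is chosen because it is a poor leaving group next to the coming C4 ketone and can later be removed in the presence of the TBS ether.

**Step 13**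
Reactants: 17 boronic ester
Product: 18 4α-alcohol (1S,2S,4S,5S,6S): C4-OH α, C6-OTES β, C2-OTBS β, H5 α, C8=C9 alkene
Conditions: 30% H2O2, aq NaOH, THF, 0 °C
Reagents that add atoms: hydrogen peroxide, OO
Why: Alkaline peroxide oxidation of the secondary boronic ester proceeds by 1,2-migration with retention and touches neither the trisubstituted alkene nor the silyl ethers, and the configuration at C4 is of no consequence because it is lost in the next step.

**Step 14**
Reactants: 18 4α-alcohol
Product: 19 C4 ketone (1S,2S,5R,6S): cyclopentanone C4=O, H5 α, C6-OTES β, C2-OTBS β, C8=C9 alkene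
Conditions: Dess–Martin periodinane, NaHCO3, CH2Cl2, 0 °C → rt
Reagents that add atoms: none
Why: Dess–Martin oxidation under bicarbonate buffering converts the cyclopentanol into the ketone without acid or base strong enough to epimerise C5 or to expel the C6 silyloxy group.

**Step 15**
Reactants: 19 C4 ketone
Product: 20 tertiary alcohol (1S,2S,4S,5R,6S): C4-OH β, C4-isopropyl α, C6-OTES β, C2-OTBS β, C8=C9 alkene
Conditions: i-PrMgCl, anhydrous CeCl3, THF, −78 °C; aq NH4Cl
Reagents that add atoms: isopropylmagnesium chloride, CC(C)[Mg]Cl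
Why: Organocerium 1,2-addition, in which the weakly basic, strongly oxophilic isopropylcerium reagent adds to the enolisable, hindered cyclopentanone instead of deprotonating or reducing it and should approach from the α face, which carries only H5 and H3, because the β face is covered by the C1 methyl, the C2 silyl ether and the C6 silyloxy group, so that the C4 hydroxyl ends up β (4S).

**Step 16**
Reactants: 20 bis-silyl ether
Product: 21 4β,6β-diol (1S,2S,4S,5R,6S): C6-OH and C4-OH free, C2-OTBS, C8=C9 alkene
Conditions: pyridinium p-toluenesulfonate (cat.), MeOH, 0 °C → rt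
Reagents that add atoms: none
Why: Mild acid-catalysed methanolysis distinguishes the two silyl ethers by size, cleaving the triethylsilyl group while the neopentyl-type TBS ether at C2, the tertiary alcohol and the alkene stay intact.

**Step 17**
Reactants: 21 diol
Product: 22 8β,9β-epoxy diol (1S,2S,4S,5R,6S,8R,9S): C2-OTBS retained
Conditions: VO(acac)2 (5 mol %), t-BuOOH (decane), CH2Cl2, 0 °C → rt
Reagents that add atoms: tert-butyl hydroperoxide, CC(C)(C)OO
Why: Hydroxyl-directed epoxidation, in which the vanadium peroxide complex is bound to the axial 6β-hydroxyl (homoallylic to C8=C9 and supported by the 4β-hydroxyl) and hands its oxygen to the same β face, which sets 8R,9S against the steric bias that an undirected peracid would follow.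

**Step 18**
Reactants: 22 epoxy diol; 23 3,4-dimethoxybenzoyl chloride
Product: 24 C6 veratrate (1S,2S,4S,5R,6S,8R,9S): C6-O-(3,4-dimethoxybenzoyl), C4-OH free, C2-OTBS, 8β,9β-epoxide
Conditions: 23, Et3N, 4-(dimethylamino)pyridine (cat.), CH2Cl2, 40 °C
Reagents that add atoms: 3,4-dimethoxybenzoyl chloride 23, COc1ccc(C(Cl)=O)cc1OC
Why: Acylation with an acyl chloride under nucleophilic catalysis esterifies the only free secondary hydroxyl, since the tertiary C4 alcohol is too hindered and C2 is still silylated, and the basic medium spares the epoxide.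

**Step 19**
Reactants: 24 C6 veratrate
Product: 25 C2 alcohol (1S,2S,4S,5R,6S,8R,9S): C2-OH and C4-OH free, C6 veratrate, 8β,9β-epoxide
Conditions: Bu4NF, AcOH, THF, rt → 40 °C
Reagents that add atoms: none
Why: Fluoride-induced desilylation, buffered with acetic acid so that no free alkoxide is present, removes the TBS group without acyl migration, ester cleavage or epoxide opening.

**Step 20**
Reactants: 25 C2 alcohol
Product: 26 target CNP0330776.1 (1S,2S,4S,5R,6S,8R,9S)
Conditions: Ac2O, pyridine, 4-(dimethylamino)pyridine (cat.), CH2Cl2, rt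
Reagents that add atoms: acetic anhydride, CC(=O)OC(C)=O
Why: Standard acetylation of the secondary C2 alcohol, under which the tertiary, hydrogen-bonded C4 hydroxyl does not react, so the product is the target with all seven stereocentres in place.

**Compound list**

1 | 2-methylcyclopentane-1,3-dione | CC1C(=O)CCC1=O | starting material
2 | 3-bromo-2-methylcyclopent-2-en-1-one | CC1=C(Br)CCC1=O | intermediate
3 | (1S)-3-bromo-2-methylcyclopent-2-en-1-ol | BrC1=C(C)[C@@H](O)CC1 | intermediate
4 | {[(1S)-3-bromo-2-methylcyclopent-2-en-1-yl]oxy}(tert-butyl)dimethylsilane | BrC1=C(C)[C@@H](O[Si](C)(C)C(C)(C)C)CC1 | intermediate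
5 | 2-methylbut-3-enoic acid (racemic) | C=CC(C)C(=O)O | starting material
6 | 1-(1H-imidazol-1-yl)-2-methylbut-3-en-1-one (not isolated) | C=CC(C)C(=O)n1ccnc1 | intermediate
7 | N-methoxy-N,2-dimethylbut-3-enamide (racemic) | C=CC(C)C(=O)N(C)OC | intermediate
8 | [(3S)-3-(tert-butyldimethylsilyloxy)-2-methylcyclopent-1-en-1-yl]lithium (not isolated) | [Li]C1=C(C)[C@@H](O[Si](C)(C)C(C)(C)C)CC1 | intermediate
9 | 1-[(3S)-3-(tert-butyldimethylsilyloxy)-2-methylcyclopent-1-en-1-yl]-2-methylbut-3-en-1-one (both C8 epimers) | C=CC(C)C(=O)C1=C(C)[C@@H](O[Si](C)(C)C(C)(C)C)CC1 | intermediate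
10 | (E)-silyl dienol ether, cyclopentenyl cis to vinyl | C=C/C(C)=C(/O[Si](CC)(CC)CC)C1=C(C)[C@@H](O[Si](C)(C)C(C)(C)C)CC1 | intermediate
11 | diiodomethane | ICI | starting material
12 | (1R,2S)-cyclopropane, cis-1-cyclopentenyl-2-vinyl, C6-OTES, C2-OTBS (S) | C=C[C@]1(C)C[C@]1(O[Si](CC)(CC)CC)C2=C(C)[C@@H](O[Si](C)(C)C(C)(C)C)CC2 | intermediate
13 | (1S,8aS)-1-(tert-butyldimethylsilyloxy)-6,8a-dimethyl-4-(triethylsilyloxy)-1,2,3,5,8,8a-hexahydroazulene | CC1=CC[C@]2(C)[C@@H](O[Si](C)(C)C(C)(C)C)CCC2=C(O[Si](CC)(CC)CC)C1 | intermediate
14 | (1S,8aS)-1-(tert-butyldimethylsilyloxy)-6,8a-dimethyl-1,5,8,8a-tetrahydroazulen-4(2H)-one | CC1=CC[C@]2(C)[C@@H](O[Si](C)(C)C(C)(C)C)CC=C2C(=O)C1 | intermediate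
15 | β-boryl ketone (1S,2S,4S,5R) | O=C1CC(C)=CC[C@]2(C)[C@@H](O[Si](C)(C)C(C)(C)C)C[C@H](B3OC(C)(C)C(C)(C)O3)[C@@H]12 | intermediate
16 | 6β-alcohol (1S,2S,4S,5R,6S) | O[C@H]1CC(C)=CC[C@]2(C)[C@@H](O[Si](C)(C)C(C)(C)C)C[C@H](B3OC(C)(C)C(C)(C)O3)[C@@H]12 | intermediate
17 | 6β-TES ether boronic ester (1S,2S,4S,5R,6S) | CC[Si](CC)(CC)O[C@H]1CC(C)=CC[C@]2(C)[C@@H](O[Si](C)(C)C(C)(C)C)C[C@H](B3OC(C)(C)C(C)(C)O3)[C@@H]12 | intermediate
18 | 4α-alcohol (1S,2S,4S,5S,6S) | CC[Si](CC)(CC)O[C@H]1CC(C)=CC[C@]2(C)[C@@H](O[Si](C)(C)C(C)(C)C)C[C@H](O)[C@@H]12 | intermediate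
19 | C4 ketone (1S,2S,5R,6S) | CC[Si](CC)(CC)O[C@H]1CC(C)=CC[C@]2(C)[C@@H](O[Si](C)(C)C(C)(C)C)CC(=O)[C@@H]12 | intermediate
20 | tertiary alcohol (1S,2S,4S,5R,6S) | CC[Si](CC)(CC)O[C@H]1CC(C)=CC[C@]2(C)[C@@H](O[Si](C)(C)C(C)(C)C)C[C@](O)(C(C)C)[C@@H]12 | intermediate
21 | 4β,6β-diol (1S,2S,4S,5R,6S) | O[C@H]1CC(C)=CC[C@]2(C)[C@@H](O[Si](C)(C)C(C)(C)C)C[C@](O)(C(C)C)[C@@H]12 | intermediate
22 | 8β,9β-epoxy diol (1S,2S,4S,5R,6S,8R,9S) | O[C@H]1C[C@@]2(C)O[C@H]2C[C@]2(C)[C@@H](O[Si](C)(C)C(C)(C)C)C[C@](O)(C(C)C)[C@@H]12 | intermediate
23 | 3,4-dimethoxybenzoyl chloride | COc1ccc(C(Cl)=O)cc1OC | starting material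
24 | C6 veratrate, C2-OTBS | COc1ccc(C(=O)O[C@H]2C[C@@]3(C)O[C@H]3C[C@]3(C)[C@@H](O[Si](C)(C)C(C)(C)C)C[C@](O)(C(C)C)[C@@H]23)cc1OC | intermediate
25 | C6 veratrate, C2-OH | COc1ccc(C(=O)O[C@H]2C[C@@]3(C)O[C@H]3C[C@]3(C)[C@@H](O)C[C@](O)(C(C)C)[C@@H]23)cc1OC | intermediate
26 | CNP0330776.1 | COc1ccc(C(=O)O[C@H]2C[C@@]3(C)O[C@H]3C[C@]3(C)[C@@H](OC(C)=O)C[C@](O)(C(C)C)[C@@H]23)cc1OC | target

**Step count**

Total step count: 20. Longest linear sequence: 19 (steps 1–3 and 5–20; step 4 is the side branch).

**Steps most likely to fail**

**Step 8.** The cyclopropane isomers may not interconvert fast enough. Bond formation syn to the C2 silyl ether (loss of face selectivity at C1) or the homodienyl 1,5-hydrogen shift of the trans isomers would then compete with the wanted shift.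

The fallback sets out from 4 and returns at 14. It builds C1 and the seven-membered ring separately. Bromide 4 is lithiated to 8 as in step 5 and acylated with N-methoxy-N,3-dimethylbut-3-enamide F1, which is made from commercial 3-methylbut-3-enoic acid in the manner of step 4. This gives the methallyl ketone 1-[(3S)-3-(tert-butyldimethylsilyloxy)-2-methylcyclopent-1-en-1-yl]-3-methylbut-3-en-1-one F2. Copper-mediated conjugate allylation (allylmagnesium bromide, CuBr·SMe2, LiCl, TESCl, THF, −78 °C) anti to the C2 silyl ether creates quaternary C1 and is trapped as the triethylsilyl enol ether F3. Saegusa–Ito oxidation with Pd(OAc)2 gives the monocyclic C4=C5 enone F4, which carries allyl at C1 and a methallyl ketone side chain. Ring-closing metathesis (second-generation Grubbs catalyst, CH2Cl2, reflux) then joins C8 to C9 and delivers 14.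

**Step 7.** The zinc carbenoid may attack the terminal vinyl group or both alkenes, and zinc iodide may cleave the enol ether or the cyclopropyl silyl ether.

The fallback sets out from 9 and returns at 12. It uses a metal enolate in place of the silyl enol ether. Ketone 9 is deprotonated (LiN(SiMe3)2, THF, −78 °C) to the lithium dienolate F5. Its oxygen-bearing double bond is cyclopropanated by the samarium carbenoid from SmI2 and CH2I2 (THF, −78 °C → rt). This is a known route from ketone enolates to cyclopropanols, in which the metal alkoxide guides the carbenoid. It gives the cis-1-cyclopentenyl-2-vinylcyclopropanol F6. Silylation (TESCl, imidazole, DMF, 0 °C) gives 12, and the isomers converge in step 8 as before.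

**Step 11.** Face selectivity of hydride delivery at C6 may be poor or reversed if the seven-membered ring adopts a conformation in which the α face is the more crowded one.

**Further compounds**

F1 | step 8 | N-methoxy-N,3-dimethylbut-3-enamide | C=C(C)CC(=O)N(C)OC
F2 | step 8 | 1-[(3S)-3-(tert-butyldimethylsilyloxy)-2-methylcyclopent-1-en-1-yl]-3-methylbut-3-en-1-one | C=C(C)CC(=O)C1=C(C)[C@@H](O[Si](C)(C)C(C)(C)C)CC1
F3 | step 8 | triethylsilyl enol ether with allyl and methyl at C1 (1S,2S), methallyl at C6 | C=CC[C@]1(C)[C@@H](O[Si](C)(C)C(C)(C)C)CCC1=C(O[Si](CC)(CC)CC)CC(C)=C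
F4 | step 8 | monocyclic C4=C5 enone with allyl at C1 (1S,2S) and methallyl ketone side chain | C=CC[C@]1(C)[C@@H](O[Si](C)(C)C(C)(C)C)CC=C1C(=O)CC(C)=C
F5 | step 7 | lithium dienolate of 9 | C=CC(C)=C(O[Li])C1=C(C)[C@@H](O[Si](C)(C)C(C)(C)C)CC1
F6 | step 7 | (1R,2S)-1-[(3S)-3-(tert-butyldimethylsilyloxy)-2-methylcyclopent-1-en-1-yl]-2-ethenyl-2-methylcyclopropan-1-ol | C=C[C@]1(C)C[C@]1(O)C2=C(C)[C@@H](O[Si](C)(C)C(C)(C)C)CC2
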